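In the early minutes of Sunday's run the two substrates together fall steeply, and the slope then eases, so the useful number for your flask is the time in which the two substrates together drop to half of their charge, here 2.13 min as read from Sunday's last point: the half-conversion time. Its inverse, 0.469 min⁻¹, is my estimate of the starting slope as a share of the charge. In your flask the coupling partner is charged equal to the two substrates together, so both fall in step and I take the rate as going with the square of what is left. On that reckoning, after n half-conversion times, the share left is one over one plus n.

| setting | Sunday's | Wednesday's | Thursday's | flask |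
|---|---|---|---|---|
| left-handed substrate | 0.050 M | 0.050 M | 0.050 M | 0.050 M |
| right-handed substrate | 0.050 M | 0.050 M | 0.050 M | 0.050 M |
| coupling partner | 0.10 M | 0.10 M | 0.10 M | 0.100 M |
| free catalyst | 5 mM | 5 mM | 2.5 mM | 5.0 mM |
| racemization catalyst | 4.8 mM | 19 mM | 9.5 mM | 9.5 mM |
| impurity | 1.2 mM | 1.2 mM | 1.2 mM | 1.2 mM |
| remark | run made earlier | run made earlier | run made earlier |  |
| time |  |  |  | 6.0 min |

| run | time / min | left-handed substrate / % | right-handed substrate / % | left-handed product / % |
|---|---|---|---|---|
| Sunday's | 0.500 | 35.7 | 43.7 | 15.0 |
| Sunday's | 1.00 | 31.2 | 37.9 | 23.0 |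
| Sunday's | 1.50 | 24.4 | 34.3 | 30.7 |
| Sunday's | 2.00 | 22.3 | 29.6 | 33.3 |
| Sunday's | 2.50 | 19.5 | 28.2 | 38.9 |
| Sunday's | 3.00 | 18.6 | 25.4 | 40.5 |
| Sunday's | 4.00 | 13.6 | 21.2 | 44.3 |
| Wednesday's | 0.250 | 42.8 | 45.9 | 9.2 |
| Wednesday's | 0.417 | 40.9 | 43.2 | 13.1 |
| Wednesday's | 0.667 | 37.2 | 38.0 | 16.3 |
| Wednesday's | 1.00 | 31.1 | 34.2 | 23.4 |
| Wednesday's | 1.50 | 26.0 | 31.8 | 30.1 |
| Wednesday's | 2.50 | 17.7 | 24.3 | 39.6 |
| Wednesday's | 4.00 | 16.3 | 19.0 | 46.9 |
| Thursday's | 0.250 | 44.2 | 48.8 | 2.5 |
| Thursday's | 0.500 | 42.7 | 44.7 | 8.6 |
| Thursday's | 1.00 | 38.4 | 41.4 | 14.1 |
| Thursday's | 2.00 | 31.6 | 35.2 | 23.7 |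
| Thursday's | 4.00 | 23.1 | 28.0 | 35.0 |

(each reading ± 1 percentage point)

- free catalyst is single-handed; left-handed substrate and right-handed substrate are mirror images of each other, charged as a racemate, each of them at the stated concentration
- an excess is the difference of the two amounts in percent of their sum
- an excess is below zero if the other one leads

1. part of the left-handed substrate and right-handed substrate charged together that has reacted at 6.0 min
2. excess of left-handed product over right-handed product in the product at 6.0 min
3. excess of right-handed substrate over left-handed substrate among what is left of the two at 6.0 min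

Thursday's run, with half of Sunday's free catalyst and twice its racemization catalyst, reads 4.18 min, twice as long. Wednesday's run, with 3.96 times Sunday's racemization catalyst, reads 2.18 min, about the same.

Your flask has Sunday's free catalyst, so I draw its curve with Sunday's half-conversion time. It crosses half at 2.13 min, where the slope is already down to a quarter of its starting value. A quarter is left at 6.39 min, and from there the curve flattens towards complete conversion. The asked 6.0 min is 2.81 half-conversion times, which leaves 26.2% and makes my conversion 73.8%.

The forecast gives 74% reacted, 43% product excess and 7% substrate excess, holding that “Racemization hardly changes the rate”.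

The flask gives 74.5% reacted, 37.2% product excess and 15.3% substrate excess, the last above the forecast's value.

    2 racemization catalyst ⇌ resting dimer (K = 4000 M⁻¹, k = 1.10 M⁻¹ s⁻¹)
    left-handed substrate + racemization catalyst ⇌ right-handed substrate + racemization catalyst, rate k2*[racemization catalyst]*[left-handed substrate] forward; the back reaction follows from the equilibrium constant (k = 2.39 M⁻¹ s⁻¹)
    coupling partner + free catalyst + right-handed substrate → free catalyst + right-handed product (k = 9.44 M⁻² s⁻¹)
    coupling partner + free catalyst + left-handed substrate → free catalyst + left-handed product (k = 25.1 M⁻² s⁻¹)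
    coupling partner → decomposition product (k = 4.59 × 10⁻⁶ s⁻¹)
    racemization catalyst + impurity → spent catalyst (k = 256 M⁻¹ s⁻¹)

In your flask at 6.00 min the racemization catalyst stands at 14.0% of its charge, with 73.3% held as resting dimer, its resting state, and 12.6% as spent catalyst. Your flask has 25.5% of its substrates left after those 2.81 half-conversion times. For the neighbour flask charged with 0.020 M of free catalyst, the half-conversion time cut in proportion comes to 0.534 min, so the same 6.0 min reckons to 8.17% left, and that flask has reacted 91.8%.

The runs were computed for an exercise, and the scatter is random.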